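**Plan**

- Retrosynthetic cuts: C8=C17 and C11–C12 (side chain) go first, and the hydroxy acid is masked as the C19→O2 lactone. In ring A the bonds C2–C3, C3–C4 and C4–C18 are cut together, which shrinks ring A to a cyclopentanone β-keto ester (C10–C1–C2–C4–C5). Then follow C2–C4 (Dieckmann), C10–C1 and C9–C11 (three-component coupling on a ring B enone) and ring B itself (Michael/aldol).
- Enabling feature: ring A carries C2(O)–C3H2–C4(CH3)(CO2H), a γ-oxygenated α-methyl acid. A zinc carbenoid should make exactly this from a ring-fused β-keto ester by inserting one CH2 between ketone and α-carbon (C3) and a second CH2 at the α-carbon (C18).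
- Forward order: ring B enone → three-component coupling → trans-hydrindane β-keto ester (ring A as a five-membered ring) → ring expansion to the trans-decalin with C4 quaternary → C2 reduction and lactone → side chain by vinylogous Michael addition → C8 methylene → hydrolysis.
- Stereochemistry: C5 from an enamine organocatalyst; C10 by addition anti to the C5 substituent; C4 and C2 by attack anti to the axial C20 methyl; C9 by axial protonation; C13=C14 (E) from the s-trans dienolate.

Key step: step 6

Remark: labdane numbering is used (ring A = C1–C5, C10; ring B = C5–C10; C17 = methylene carbon; C18 = methyl on C4; C19 = carboxyl on C4; C20 = methyl on C10). The target is taken as the ent-labdane (2R,4R,5S,9R,10S), in which 2-OH, C19 and C20 lie on one face, all three axial on ring A.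

**Step 1**
Reactants: 1 tert-butyl 4-oxobutanoate; 2 but-3-en-2-one
Product: 4 tert-butyl 2-[(1R)-4-oxocyclohex-2-en-1-yl]acetate, via keto aldehyde 3 (not isolated)
Conditions: (R)-2-[diphenyl(trimethylsilyloxy)methyl]pyrrolidine (10 mol %), ethyl 3,4-dihydroxybenzoate (20 mol %), neat, 4 °C; then KOH (0.1 M aq.), n-Bu4NHSO4 (cat.), THF, 40 °C
Reagents that add atoms: none
Why: Enamine-catalysed asymmetric Michael addition of the aldehyde to the enone followed by intramolecular aldol condensation (Robinson-type annulation) should give the 4-substituted cyclohexenone, the diarylmethyl group of the catalyst shielding one enamine face so that the future C5 is expected to be set as R.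

**Step 2**
Reactants: 4 tert-butyl 2-[(1R)-4-oxocyclohex-2-en-1-yl]acetate
Product: 6 tert-butyl 2-[(1R)-2-methyl-4-oxocyclohex-2-en-1-yl]acetate, via silyl enol ether 5 (not isolated)
Conditions: Me2CuLi, Me3SiCl, THF, −78 °C; then Pd(OAc)2 (10 mol %), O2 (1 atm), DMSO, rt
Reagents that add atoms: lithium dimethylcuprate, [Li+].C[Cu-]C
Why: Cuprate conjugate addition (anti to the C5 arm, a centre that is erased again) with silyl trapping, followed by Saegusa–Ito dehydrogenation of the silyl enol ether, should return the enone with the future C20 methyl on C10 and leave C5 untouched.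

**Step 3**
Reactants: 6 tert-butyl 2-[(1R)-2-methyl-4-oxocyclohex-2-en-1-yl]acetate; 7 tert-butyl[(1-methoxyethenyl)oxy]dimethylsilane; 8 chloro(methoxy)methane
Product: 10 tert-butyl 2-[(1R,2R,3S)-2-(2-methoxy-2-oxoethyl)-3-(methoxymethyl)-2-methyl-4-oxocyclohexyl]acetate, via silyl enol ether 9 (not isolated)
Conditions: HNTf2 (5 mol %), CH2Cl2, −78 °C; then MeOCH2Cl, ZnBr2 (10 mol %), −78 → −20 °C
Reagents that add atoms: none
Why: A Mukaiyama–Michael addition followed by Lewis-acid alkylation of the regiodefined silyl enol ether with the α-chloro ether joins three components around ring B, the ketene acetal attacking C10 anti to the pseudoaxial C5 arm (C1 arm and C4 arm trans, the later trans ring fusion) and the methoxymethyl cation entering C9 anti to the C10 methyl, a centre that is of no consequence because C9 is made trigonal in step 8.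

**Step 4**
Reactants: 10 tert-butyl 2-[(1R,2R,3S)-2-(2-methoxy-2-oxoethyl)-3-(methoxymethyl)-2-methyl-4-oxocyclohexyl]acetate
Product: 11 tert-butyl 2-[(6S,7R,8R)-7-(2-methoxy-2-oxoethyl)-6-(methoxymethyl)-7-methyl-1,4-dioxaspiro[4.5]decan-8-yl]acetate
Conditions: Me3SiOCH2CH2OSiMe3, Me3SiOTf (5 mol %), CH2Cl2, −78 → −20 °C
Reagents that add atoms: 1,2-bis(trimethylsilyloxy)ethane, C[Si](C)(C)OCCO[Si](C)(C)C
Why: Ketalisation by trans-silylation under Me3SiOTf catalysis is aprotic and cold and should mask the hindered C8 ketone (so that only the ester arms react in step 5) without β-elimination of methanol or loss of the tert-butyl ester; no stereocentre is formed.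

**Step 5**
Reactants: 11 tert-butyl 2-[(6S,7R,8R)-7-(2-methoxy-2-oxoethyl)-6-(methoxymethyl)-7-methyl-1,4-dioxaspiro[4.5]decan-8-yl]acetate
Product: 12 trans-hydrindane β-keto tert-butyl ester
Conditions: KOt-Bu (2.2 equiv), THF, 0 °C → rt; AcOH
Reagents that add atoms: none
Why: In this Dieckmann condensation only the methyl ester can act as acyl donor, so the C4 enolate of the tert-butyl ester should close onto C2 and give the five-membered β-keto ester regiospecifically, trans-fused because C5 and C10 are already fixed, with C4 epimerisable and of no consequence.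

**Step 6**
Reactants: 12 trans-hydrindane β-keto tert-butyl ester
Product: 16 trans-decalin keto ester, via zinc cyclopropoxide 13 (not isolated), via zinc ester enolate 14 (not isolated), via zinc homoenolate 15 (not isolated)
Conditions: Et2Zn (6 equiv), CH2I2 (6 equiv), CH2Cl2, 0 °C → rt; Me3SiCl (20 mol %), rt; aq. NH4Cl
Reagents that add atoms: diiodomethane, ICI
Why: Proposed new method: the zinc enolate of 12 should be cyclopropanated across C2=C4 by EtZnCH2I to the bicyclo[3.1.0]hexane zinc cyclopropoxide 13, whose shared C2–C4 bond then fragments (donor–acceptor cyclopropane opening), so that the five-membered ring becomes six-membered ring A with C3 inserted and C2 restored as ketone, giving the zinc ester enolate 14; 14 should take up a second methylene from the excess carbenoid at C4 to give the quaternary β-zincio ester 15, which is protonated on work-up to the C18 methyl. The closest known reaction types are the zinc-carbenoid chain extension of β-keto esters to γ-keto esters and its tandem homoenolate variant, which gives α-methyl γ-keto esters from acyclic substrates; new here is the ring-fused cyclic β-keto ester, which turns chain extension into ring expansion and makes the methylated carbon quaternary. Ring A is therefore not closed by cyclisation but reaches its final size by one-carbon ring expansion (cyclopropanation across the enolate, then cleavage of the bond common to both small rings), and the strained trans-hydrindane relaxes to a trans-decalin. C4 is set in the second methylene transfer: the carbenoid should approach planar C4 of 14 on the face anti to the axial C20 methyl, because the syn face is blocked 1,3-diaxially, which places the new CH2 equatorial and the ester axial on the face of C20; C5 and C10 are carried over unchanged. The step needs chemoselectivity for the β-keto ester, secured by the absence of any alkene at this stage (C8 is a ketal, C9 carries an ether), and a complete second methylene transfer, for which the excess carbenoid and Me3SiCl activation are provided.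

**Step 7**
Reactants: 16 trans-decalin keto ester
Product: 17 axial C2 alcohol
Conditions: LiBH(s-Bu)3, THF, −78 °C; H2O
Reagents that add atoms: none
Why: In this ketone reduction the bulky trialkylborohydride must attack C2 along the equatorial line, because the axial line is closed by the syn-axial C20 methyl and C19 ester, and should therefore give the axial alcohol on the face of C20 and C19.

**Step 8**
Reactants: 17 axial C2 alcohol
Product: 19 methylene keto lactone, via methoxymethyl keto lactone 18 (not isolated)
Conditions: CF3CO2H/CH2Cl2/H2O (10:10:1), 0 °C → rt; evaporation from toluene; DBU (2 equiv), CH2Cl2, rt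
Reagents that add atoms: water, O
Why: Acidolysis should cleave the tert-butyl ester and the dioxolane, the syn-axial 2-hydroxyl and C19 acid should close to the bridged γ-lactone (lactonisation), and base-induced β-elimination (E1cB) of methanol then unveils the C9=C11 enone; no stereocentre is formed and C9 becomes trigonal.

**Step 9**
Reactants: 20 methyl 3-methylbut-2-enoate
Product: 21 1-methoxy-3-methyl-1-(trimethylsilyloxy)buta-1,3-diene
Conditions: LiN(i-Pr)2, THF, −78 °C; Me3SiCl
Reagents that add atoms: chlorotrimethylsilane, C[Si](C)(C)Cl
Why: Kinetic γ-deprotonation of the β,β-dimethylacrylate and O-silylation of the lithium dienolate is the standard preparation of the silyl dienol ether (ketene acetal geometry of no consequence); no stereocentre is formed.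

**Step 10**
Reactants: 19 methylene keto lactone; 21 1-methoxy-3-methyl-1-(trimethylsilyloxy)buta-1,3-diene
Product: 23 keto enoate lactone, via silyl enol ether 22 (not isolated)
Conditions: HNTf2 (5 mol %), CH2Cl2, −78 °C; then 1 M HCl, THF, 0 °C
Reagents that add atoms: none
Why: In this vinylogous Mukaiyama–Michael addition, γ-attack of the dienolate on the enone terminus C11 should build the whole side chain, the s-trans dienolate leading to the E enoate, and protonation of the C8 enol ether at C9 along the axial line anti to the C20 methyl (also the thermodynamic outcome) should set the equatorial side chain.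

**Step 11**
Reactants: 23 keto enoate lactone
Product: 24 methylene enoate lactone
Conditions: Zn, CH2Br2, TiCl4, THF/CH2Cl2, 0 °C → rt
Reagents that add atoms: dibromomethane, BrCBr
Why: Methylenation with the non-basic Zn/CH2Br2/TiCl4 reagent (Lombardo methylenation) is selective for ketones over the lactone and the enoate and should convert the hindered C8 ketone into the exocyclic methylene without epimerising C9.

**Step 12**
Reactants: 24 methylene enoate lactone
Product: 25 (2R,4R,5S,9R,10S)-2-hydroxylabda-8(17),13E-diene-15,19-dioic acid
Conditions: LiOH, THF/MeOH/H2O, 40 °C; then 1 M HCl to pH 4, 0 °C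
Reagents that add atoms: lithium hydroxide, [Li+].[OH-]
Why: Saponification should open the strained γ-lactone and cleave the methyl ester by acyl–oxygen fission (C2 retained), and cold acidification to pH 4 should free the hydroxy diacid before it can relactonise.

**Compound list**

1 | tert-butyl 4-oxobutanoate | O=CCCC(=O)OC(C)(C)C | starting material
2 | but-3-en-2-one | C=CC(C)=O | starting material
3 | tert-butyl (3R)-3-formyl-6-oxoheptanoate (keto aldehyde) | CC(=O)CC[C@H](CC(=O)OC(C)(C)C)C=O | intermediate
4 | tert-butyl 2-[(1R)-4-oxocyclohex-2-en-1-yl]acetate | O=C1CC[C@H](CC(=O)OC(C)(C)C)C=C1 | intermediate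
5 | tert-butyl 2-[(1R,2R)-2-methyl-4-(trimethylsilyloxy)cyclohex-3-en-1-yl]acetate (silyl enol ether; methyl trans to the acetate arm) | C[Si](C)(C)OC1CC[C@H](CC(=O)OC(C)(C)C)[C@@H](C)C=1 | intermediate
6 | tert-butyl 2-[(1R)-2-methyl-4-oxocyclohex-2-en-1-yl]acetate | O=C1CC[C@H](CC(=O)OC(C)(C)C)C(C)=C1 | intermediate
7 | tert-butyl[(1-methoxyethenyl)oxy]dimethylsilane | C=C(OC)O[Si](C)(C)C(C)(C)C | starting material
8 | chloro(methoxy)methane | COCCl | starting material
9 | C8 tert-butyldimethylsilyl enol ether of the Michael adduct (C8=C9; C10 bears methyl and CH2CO2Me, the latter trans to the C5 arm) | CC(C)(C)[Si](C)(C)OC1CC[C@H](CC(=O)OC(C)(C)C)[C@@](C)(CC(=O)OC)C=1 | intermediate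
10 | tert-butyl 2-[(1R,2R,3S)-2-(2-methoxy-2-oxoethyl)-3-(methoxymethyl)-2-methyl-4-oxocyclohexyl]acetate | O=C1CC[C@H](CC(=O)OC(C)(C)C)[C@@](C)(CC(=O)OC)[C@H]1COC | intermediate
11 | tert-butyl 2-[(6S,7R,8R)-7-(2-methoxy-2-oxoethyl)-6-(methoxymethyl)-7-methyl-1,4-dioxaspiro[4.5]decan-8-yl]acetate | O1CCOC12CC[C@H](CC(=O)OC(C)(C)C)[C@@](C)(CC(=O)OC)[C@H]2COC | intermediate
12 | trans-hydrindane β-keto tert-butyl ester (five-membered ring C10–C1–C2(=O)–C4H(CO2t-Bu)–C5; H5 anti to C20; C8 dioxolane; C9 CH2OMe anti to C20; C4 epimerisable) | O1CCOC12CC[C@H]3[C@@](C)(CC(=O)[C@@H]3C(=O)OC(C)(C)C)[C@H]2COC | intermediate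
13 | zinc cyclopropoxide (C3 bridging C2 and C4 of 12, on the face anti to C20; C2–O–ZnEt) | O1CCOC12CC[C@H]3[C@@](C)(C[C@]4(O[Zn]CC)C[C@]34C(=O)OC(C)(C)C)[C@H]2COC | intermediate
14 | zinc ester enolate (ring A six-membered; C2 ketone; C4=C19 enolate) | O1CCOC12CC[C@H]3[C@@](C)(CC(=O)CC3=C(O[Zn]CC)OC(C)(C)C)[C@H]2COC | intermediate
15 | zinc homoenolate (C4 bears CH2ZnI anti to C20 and CO2t-Bu syn to C20) | O1CCOC12CC[C@H]3[C@@](C)(CC(=O)C[C@@]3(C[Zn]I)C(=O)OC(C)(C)C)[C@H]2COC | intermediate
16 | trans-decalin keto ester (C2 ketone; C4 methyl equatorial and CO2t-Bu axial syn to C20; C8 dioxolane; C9 CH2OMe anti to C20) | O1CCOC12CC[C@H]3[C@@](C)(CC(=O)C[C@@]3(C)C(=O)OC(C)(C)C)[C@H]2COC | intermediate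
17 | axial C2 alcohol (as 16 with 2-OH axial, syn to C20 and C19) | O1CCOC12CC[C@H]3[C@@](C)(C[C@@H](O)C[C@@]3(C)C(=O)OC(C)(C)C)[C@H]2COC | intermediate
18 | methoxymethyl keto lactone (C19→O2 γ-lactone; C8 ketone; C9 CH2OMe) | O=C1CC[C@H]2[C@@](C)(C[C@@H]3C[C@@]2(C)C(=O)O3)[C@H]1COC | intermediate
19 | methylene keto lactone (C19→O2 γ-lactone; C8 ketone; C9=C11H2) | O=C1CC[C@H]2[C@@](C)(C[C@@H]3C[C@@]2(C)C(=O)O3)C1=C | intermediate
20 | methyl 3-methylbut-2-enoate | COC(=O)C=C(C)C | starting material
21 | 1-methoxy-3-methyl-1-(trimethylsilyloxy)buta-1,3-diene | C=C(C)C=C(OC)O[Si](C)(C)C | intermediate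
22 | C8 trimethylsilyl enol ether of the vinylogous Michael adduct (C8=C9; complete E side chain) | C[Si](C)(C)OC1CC[C@H]2[C@@](C)(C[C@@H]3C[C@@]2(C)C(=O)O3)C=1CC/C(C)=C/C(=O)OC | intermediate
23 | keto enoate lactone (C8 ketone; C9 side chain equatorial, syn to C20; methyl (E)-enoate; C19→O2 lactone) | O=C1CC[C@H]2[C@@](C)(C[C@@H]3C[C@@]2(C)C(=O)O3)[C@@H]1CC/C(C)=C/C(=O)OC | intermediate
24 | methylene enoate lactone (15-methyl ester 19,2-lactone of the target) | C=C1CC[C@H]2[C@@](C)(C[C@@H]3C[C@@]2(C)C(=O)O3)[C@@H]1CC/C(C)=C/C(=O)OC | intermediate
25 | (2R,4R,5S,9R,10S)-2-hydroxylabda-8(17),13E-diene-15,19-dioic acid (ent-labdane series) | C=C1CC[C@H]2[C@@](C)(C[C@@H](O)C[C@@]2(C)C(=O)O)[C@@H]1CC/C(C)=C/C(=O)O | target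

**Step count**

Total: 12 steps. Longest linear sequence: 11 steps (steps 1–8 and 10–12; step 9 prepares the dienolate on a side branch).

**Steps most likely to fail**

Step 6. The ring-fused, α-branched zinc enolate may be cyclopropanated only sluggishly, and the second methylene transfer to the hindered tertiary zinc enolate may stay incomplete or lose facial control, leaving the ring-expanded ester without C18. The fallback uses known chemistry and sets out from 12. C-alkylation with CH2Br2 (NaH, HMPA/THF) should give the bromomethyl β-keto ester F1. Bu3SnH/AIBN (benzene, 80 °C) should then effect the Dowd–Beckwith radical ring expansion to the C4–H keto ester F2. LiBH(s-Bu)3 should reduce this to the axial C2 alcohol F3. Formation of the alkoxide ester-enolate dianion with LiN(i-Pr)2 (2.2 equiv) and C-methylation with MeI, anti to the C20 methyl and to the axial O–Li, returns to the route at 17.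

Step 3. The β,β-disubstituted and γ-branched enone may react too slowly with the ketene acetal, so that facial selectivity at C10 erodes or the tert-butyl ester is lost under prolonged Lewis-acid exposure. The fallback sets out from 6. A Hosomi–Sakurai conjugate allylation (allyltrimethylsilane, TiCl4, CH2Cl2, −78 °C), with the titanium enolate trapped in the flask by MeOCH2Cl, should give the C10-allyl ketone F4. Ozonolysis in methanolic NaOH/CH2Cl2 at −78 °C converts the terminal alkene directly into the methyl ester and returns to the route at 10.

Step 10. The dienolate may attack through its α-carbon instead of its γ-carbon, E/Z control at C13=C14 may be poor, or the reactive methylene ketone may oligomerise before it is intercepted. The fallback sets out from 19. TiCl4-mediated conjugate propargylation with allenyltributylstannane should give the alkynyl keto lactone F5, with C9 set by the same axial protonation. Zn/CH2Br2/TiCl4 methylenation should give the methylene alkyne F6. Negishi carboalumination (AlMe3, Cp2ZrCl2, CH2Cl2; then I2) should give the E-vinyl iodide F7 with defined geometry. Methoxycarbonylation catalysed by Pd(PPh3)4 (CO, MeOH, Et3N) returns to the route at 24.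

**Further compounds**

F1 | step 6 | bromomethyl β-keto ester (12 with CH2Br on C4, anti to C20) | O1CCOC12CC[C@H]3[C@@](C)(CC(=O)[C@@]3(CBr)C(=O)OC(C)(C)C)[C@H]2COC
F2 | step 6 | C4–H keto ester (16 without the C18 methyl; ester syn to C20) | O1CCOC12CC[C@H]3[C@@](C)(CC(=O)C[C@H]3C(=O)OC(C)(C)C)[C@H]2COC
F3 | step 6 | axial C2 alcohol of F2 (17 without the C18 methyl) | O1CCOC12CC[C@H]3[C@@](C)(C[C@@H](O)C[C@H]3C(=O)OC(C)(C)C)[C@H]2COC
F4 | step 3 | C10-allyl ketone (10 with allyl in place of CH2CO2Me) | O=C1CC[C@H](CC(=O)OC(C)(C)C)[C@@](C)(CC=C)[C@H]1COC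
F5 | step 10 | alkynyl keto lactone (23 with but-3-ynyl at C9) | O=C1CC[C@H]2[C@@](C)(C[C@@H]3C[C@@]2(C)C(=O)O3)[C@@H]1CCC#C
F6 | step 10 | methylene alkyne (F5 with C8=CH2) | C=C1CC[C@H]2[C@@](C)(C[C@@H]3C[C@@]2(C)C(=O)O3)[C@@H]1CCC#C
F7 | step 10 | E-vinyl iodide (24 with iodine in place of CO2Me) | C=C1CC[C@H]2[C@@](C)(C[C@@H]3C[C@@]2(C)C(=O)O3)[C@@H]1CC/C(C)=C/I
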